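The target is disconnected across C2–C3 and C4–C5 of the oxolane. O1 with its two carbons, C2 (aryl) and C5 (CH2), is then a carbonyl ylide of veratraldehyde. C3–C4, whose methyl and C7 carbinol arms are cis, is the ring (Z)-alkene of a γ-aryl butenolide in which the lactone carbonyl is the latent C3 methyl. One 1,3-dipolar cycloaddition closes the oxolane, makes both C–C bonds and sets C2, C3 and C4 from the single C7 stereocentre of the butenolide. Its precursors are enantiopure (S)-butenolide 6 and the α-chlorobenzyl (trimethylsilyl)methyl ether 9, made fresh and used crude. C7 is inverted at the end by oxidation and reagent-controlled reduction.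

Key step: step 4

Remark: oxolane locants are O1, C2 (aryl), C3 (methyl), C4 (carbinol arm) and C5 (CH2), the carbinol carbon is C7, and keto acid 1 is taken as a catalogue compound (otherwise one Friedel–Crafts succinoylation of 1,2-dimethoxybenzene).

Step 1
Reactants: 1 4-(3,4-dimethoxyphenyl)-4-oxobutanoic acid
Product: 3 (5S)-5-(3,4-dimethoxyphenyl)oxolan-2-one, via (S)-γ-hydroxy acid 2 (not isolated)
Conditions: RuCl[(S,S)-TsDPEN](p-cymene) (1 mol %), HCO2H/Et3N (5:2), DMF, 40 °C; then aq. HCl work-up, TsOH (cat.), toluene, 60 °C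
Reagents that add atoms: none
Why: Noyori–Ikariya asymmetric transfer hydrogenation of an aryl alkyl ketone, in which the (S,S)-TsDPEN ruthenium hydride delivers hydride through its CH/π-organised six-membered transition state to set the (S)-carbinol (same sense as acetophenone), followed by acid-promoted lactonisation of the γ-hydroxy acid with retention.

Step 2
Reactants: 3 (5S)-5-(3,4-dimethoxyphenyl)oxolan-2-one
Product: 6 (5S)-5-(3,4-dimethoxyphenyl)furan-2(5H)-one, via α-phenylselanyl lactone 4 (not isolated), via selenoxide 5 (not isolated)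
Conditions: LiN(iPr)2 (1.1 equiv), THF, −78 °C; PhSeCl, −78 °C; then AcOH, 30% aq. H2O2, 0 °C → rt
Reagents that add atoms: none
Why: Enolate α-selenenylation and selenoxide syn-elimination in one pot, which can only remove a ring β-hydrogen and so gives the conjugated butenolide, while the acetic acid buffer keeps the medium non-basic so that the C5 stereocentre, now carrying an acidic hydrogen, is not scrambled.

Step 3
Reactants: 7 3,4-dimethoxybenzaldehyde; 8 (trimethylsilyl)methanol
Product: 9 4-{chloro[(trimethylsilyl)methoxy]methyl}-1,2-dimethoxybenzene (racemic; crude solution, used at once)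
Conditions: HCl (g), CH2Cl2, anhydrous CaCl2, −20 → 0 °C; decanted, volatiles removed cold under argon, no purification
Reagents that add atoms: hydrogen chloride, Cl
Why: α-Chloro ether formation from an aldehyde, an alcohol and HCl (hemiacetal, aryl-stabilised oxocarbenium ion, chloride capture), giving a racemic centre that is of no consequence because it becomes the planar ylide carbon; the electron-rich ether ionises and hydrolyses easily, hence no purification and immediate use.

Step 4
Reactants: 9 4-{chloro[(trimethylsilyl)methoxy]methyl}-1,2-dimethoxybenzene; 6 (5S)-5-(3,4-dimethoxyphenyl)furan-2(5H)-one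
Product: 11 (1S,2S,5R,6S)-2,6-bis(3,4-dimethoxyphenyl)-3,7-dioxabicyclo[3.3.0]octan-8-one, via carbonyl ylide 10 (not isolated)
Conditions: CsF (spray-dried, 3 equiv), MeCN, 0 °C → rt; 9 (2 equiv) added slowly to 6 and CsF
Reagents that add atoms: none
Why: Fluoride attacks silicon and, with loss of chloride from the easily ionised benzylic carbon, effects a 1,3-elimination to the non-stabilised carbonyl ylide 10, which adds across the butenolide C=C in a concerted suprafacial [3+2] (π4s + π2s) cycloaddition; the closest known reaction type is the fluoride-induced carbonyl ylide cycloaddition of α-chloroalkyl silylmethyl ethers with acrylates, maleates and enones. The oxolane closes by intermolecular cycloaddition, C2–C3 and C4–C5 forming in the same step, and it is necessarily cis-fused to the lactone because the dipolarophile is a ring (Z)-alkene. C3 and C4 are set by the face of attack, which should be anti to the C7 aryl group of the (S)-butenolide, and C2 by exo approach, the ylide aryl pointing away from the lactone on the convex face, which is 2,3-trans. Regioselectivity is needed and should follow from the larger HOMO coefficient and smaller size of the CH2 terminus, which bonds to the electrophilic β-carbon next to C7 and leaves the benzylic terminus for the α-carbon. The acidic C7–H must also survive: sparingly soluble CsF, excess chloro ether (so that fluoride is consumed at silicon) and low temperature should keep the medium from deprotonating it.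

Step 5
Reactants: 11 (1S,2S,5R,6S)-2,6-bis(3,4-dimethoxyphenyl)-3,7-dioxabicyclo[3.3.0]octan-8-one
Product: 12 (1S,2S,5R,6S,8RS)-2,6-bis(3,4-dimethoxyphenyl)-3,7-dioxabicyclo[3.3.0]octan-8-ol (lactol, both anomers)
Conditions: iBu2AlH (1.2 equiv), CH2Cl2, −78 °C; aq. KNaC4H4O6 (potassium sodium tartrate) work-up
Reagents that add atoms: none
Why: Partial reduction of a γ-lactone with iBu2AlH, whose tetrahedral aluminium hemiacetal survives at −78 °C and gives the lactol on work-up, with no skeletal stereocentre touched and the new hemiacetal centre irrelevant.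

Step 6
Reactants: 12 (1S,2S,5R,6S,8RS)-2,6-bis(3,4-dimethoxyphenyl)-3,7-dioxabicyclo[3.3.0]octan-8-ol
Product: 14 (S)-(3,4-dimethoxyphenyl)[(3R,4S,5S)-5-(3,4-dimethoxyphenyl)-4-methyloxolan-3-yl]methanol, via tosylhydrazone 13 (not isolated)
Conditions: TsNHNH2 (1.2 equiv), THF, 40 °C; solvent exchange; catecholborane (3 equiv), CHCl3, 0 °C; then NaOAc·3H2O, reflux
Reagents that add atoms: none
Why: Tosylhydrazone formation from the ring-opened hydroxy aldehyde and Caglioti-type reduction with catecholborane (hydroboration of C=N, then acetate-induced loss of sulfinate and dinitrogen), which turns the lactol carbon into the C3 methyl without ever putting a leaving group on it, so that the cis C7 hydroxyl has no chance to close a second oxolane as it would onto a primary sulfonate; no stereocentre is involved.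

Step 7
Reactants: 14 (S)-(3,4-dimethoxyphenyl)[(3R,4S,5S)-5-(3,4-dimethoxyphenyl)-4-methyloxolan-3-yl]methanol
Product: 15 (3,4-dimethoxyphenyl)[(3R,4S,5S)-5-(3,4-dimethoxyphenyl)-4-methyloxolan-3-yl]methanone
Conditions: Dess–Martin periodinane (1.3 equiv), NaHCO3, CH2Cl2, 0 °C → rt
Reagents that add atoms: none
Why: Dess–Martin oxidation of a secondary benzylic alcohol, fast and buffered near neutrality, so that the C4 stereocentre next to the new ketone is not epimerised; the ketone is reduced without storage.

Step 8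
Reactants: 15 (3,4-dimethoxyphenyl)[(3R,4S,5S)-5-(3,4-dimethoxyphenyl)-4-methyloxolan-3-yl]methanone
Product: 16 (R)-(3,4-dimethoxyphenyl)[(3R,4S,5S)-5-(3,4-dimethoxyphenyl)-4-methyloxolan-3-yl]methanol (target)
Conditions: enantiopure Me-CBS [1-methyl-3,3-diphenyltetrahydro-1H,3H-pyrrolo[1,2-c][1,3,2]oxazaborole] (0.5 equiv), BH3·SMe2 (1.0 equiv), THF, −20 °C; MeOH quench
Reagents that add atoms: none
Why: Corey–Bakshi–Shibata reduction, in which the oxazaborolidine of the appropriate hand binds the ketone with the aryl group as the large substituent and delivers hydride from the coordinated borane to give the (R)-carbinol, the catalyst overriding the bias of the neighbouring C4 centre.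

Compound list
1 | 4-(3,4-dimethoxyphenyl)-4-oxobutanoic acid | COc1ccc(C(=O)CCC(=O)O)cc1OC | starting material
2 | (4S)-4-(3,4-dimethoxyphenyl)-4-hydroxybutanoic acid | OC(=O)CC[C@H](O)c1ccc(OC)c(OC)c1 | intermediate
3 | (5S)-5-(3,4-dimethoxyphenyl)oxolan-2-one | O=C1CC[C@@H](c2ccc(OC)c(OC)c2)O1 | intermediate
4 | (3RS,5S)-5-(3,4-dimethoxyphenyl)-3-(phenylselanyl)oxolan-2-one | O=C1C([Se]c2ccccc2)C[C@@H](c3ccc(OC)c(OC)c3)O1 | intermediate
5 | (5S)-3-(benzeneseleninyl)-5-(3,4-dimethoxyphenyl)oxolan-2-one (mixture of isomers at C3 and Se) | O=C1C([Se](=O)c2ccccc2)C[C@@H](c3ccc(OC)c(OC)c3)O1 | intermediate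
6 | (5S)-5-(3,4-dimethoxyphenyl)furan-2(5H)-one | O=C1C=C[C@@H](c2ccc(OC)c(OC)c2)O1 | intermediate
7 | 3,4-dimethoxybenzaldehyde | COc1ccc(C=O)cc1OC | starting material
8 | (trimethylsilyl)methanol | C[Si](C)(C)CO | starting material
9 | 4-{chloro[(trimethylsilyl)methoxy]methyl}-1,2-dimethoxybenzene (racemic) | COc1ccc(C(Cl)OC[Si](C)(C)C)cc1OC | intermediate
10 | [(3,4-dimethoxyphenyl)methylidene]oxoniomethanide (carbonyl ylide) | COc1ccc(C=[O+][CH2-])cc1OC | intermediate
11 | (1S,2S,5R,6S)-2,6-bis(3,4-dimethoxyphenyl)-3,7-dioxabicyclo[3.3.0]octan-8-one | COc1ccc([C@H]2OC[C@@H]3[C@@H](c4ccc(OC)c(OC)c4)OC(=O)[C@H]23)cc1OC | intermediate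
12 | (1S,2S,5R,6S,8RS)-2,6-bis(3,4-dimethoxyphenyl)-3,7-dioxabicyclo[3.3.0]octan-8-ol | COc1ccc([C@H]2OC[C@@H]3[C@@H](c4ccc(OC)c(OC)c4)OC(O)[C@H]23)cc1OC | intermediate
13 | N'-[{(2S,3R,4R)-2-(3,4-dimethoxyphenyl)-4-[(S)-(3,4-dimethoxyphenyl)(hydroxy)methyl]oxolan-3-yl}methylidene]-4-methylbenzenesulfonohydrazide | COc1ccc([C@H]2OC[C@H]([C@H](O)c3ccc(OC)c(OC)c3)[C@@H]2C=NNS(=O)(=O)c4ccc(C)cc4)cc1OC | intermediate
14 | (S)-(3,4-dimethoxyphenyl)[(3R,4S,5S)-5-(3,4-dimethoxyphenyl)-4-methyloxolan-3-yl]methanol | COc1ccc([C@H]2OC[C@H]([C@H](O)c3ccc(OC)c(OC)c3)[C@@H]2C)cc1OC | intermediate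
15 | (3,4-dimethoxyphenyl)[(3R,4S,5S)-5-(3,4-dimethoxyphenyl)-4-methyloxolan-3-yl]methanone | COc1ccc([C@H]2OC[C@H](C(=O)c3ccc(OC)c(OC)c3)[C@@H]2C)cc1OC | intermediate
16 | (R)-(3,4-dimethoxyphenyl)[(3R,4S,5S)-5-(3,4-dimethoxyphenyl)-4-methyloxolan-3-yl]methanol | COc1ccc([C@H]2OC[C@H]([C@@H](O)c3ccc(OC)c(OC)c3)[C@@H]2C)cc1OC | target

Total step count: 8. Longest linear sequence: 7 (steps 1, 2, 4, 5, 6, 7, 8); step 3 is the convergent branch.

Steps most likely to fail

Step 4. Fluoride may deprotonate C7–H of the butenolide, which would erode enantiopurity or move the double bond out of conjugation. The ylide may be lost to dimerisation or to capture by free aldehyde. Regio- or exo-selectivity may be incomplete. The fallback sets out from 6 and comes back at 11, building the oxolane stepwise. Copper-catalysed conjugate addition of (isopropoxydimethylsilyl)methylmagnesium chloride (CuBr·SMe2 cat., THF, −78 °C) anti to the aryl group should give (4S,5S)-5-(3,4-dimethoxyphenyl)-4-{[dimethyl(propan-2-yloxy)silyl]methyl}oxolan-2-one F1. Tamao oxidation (KF, KHCO3, H2O2, THF/MeOH) should give (4R,5S)-5-(3,4-dimethoxyphenyl)-4-(hydroxymethyl)oxolan-2-one F2, which already holds C5 and the O1 oxygen. Acetal exchange (PPTS cat., toluene, removal of methanol) with 4-(dimethoxymethyl)-1,2-dimethoxybenzene F3 (from 7 with HC(OMe)3, MeOH, TsOH cat.) should give the mixed acetal (4R,5S)-5-(3,4-dimethoxyphenyl)-4-{[(3,4-dimethoxyphenyl)(methoxy)methoxy]methyl}oxolan-2-one F4. TMSOTf and iPr2NEt (CH2Cl2, −78 → 0 °C) should turn the lactone into its silyl ketene acetal (2S,3R)-2-(3,4-dimethoxyphenyl)-3-{[(3,4-dimethoxyphenyl)(methoxy)methoxy]methyl}-5-[(trimethylsilyl)oxy]-2,3-dihydrofuran F5 and ionise the acetal. Intramolecular Mukaiyama-type addition to the oxocarbenium ion then forms C2–C3 and can only give the cis-fused lactone 11, with the aryl group expected on the convex face.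

Step 3. The electron-rich chloro ether may ionise and alkylate veratryl rings in a Friedel–Crafts sense, or be hydrolysed back to the aldehyde by the water that its formation releases. The fallback sets out from 7 and 8 and comes back at 9. The two would be condensed with removal of water (PPTS cat., toluene, Dean–Stark, 2.2 equiv of 8) to the stable, purifiable acetal 4-{bis[(trimethylsilyl)methoxy]methyl}-1,2-dimethoxybenzene F6. One alkoxy group would then be exchanged for chloride with acetyl chloride (Zn(OTf)2 cat., CH2Cl2, 0 °C), giving 9 in anhydrous solution beside inert (trimethylsilyl)methyl acetate, free of water and of excess HCl.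

Step 6. The stable cis-fused lactol may open only slowly towards the hydrazone, the electron-rich benzylic C7–O bond may ionise under the mildly acidic conditions, or C3 may epimerise through the ene-hydrazine. The fallback sets out from 12 and comes back at 14. Dithioacetalisation (ethane-1,2-dithiol, BF3·OEt2 cat., CH2Cl2, −40 °C) should give (S)-(3,4-dimethoxyphenyl)[(3R,4S,5S)-5-(3,4-dimethoxyphenyl)-4-(1,3-dithiolan-2-yl)oxolan-3-yl]methanol F7. Mozingo desulfurisation with Raney Ni (deactivated in acetone, EtOH, rt) should then give 14.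

Further compounds
F1 | step 4 | (4S,5S)-5-(3,4-dimethoxyphenyl)-4-{[dimethyl(propan-2-yloxy)silyl]methyl}oxolan-2-one | CC(C)O[Si](C)(C)C[C@@H]1[C@@H](c2ccc(OC)c(OC)c2)OC(=O)C1
F2 | step 4 | (4R,5S)-5-(3,4-dimethoxyphenyl)-4-(hydroxymethyl)oxolan-2-one | OC[C@@H]1[C@@H](c2ccc(OC)c(OC)c2)OC(=O)C1
F3 | step 4 | 4-(dimethoxymethyl)-1,2-dimethoxybenzene | COC(OC)c1ccc(OC)c(OC)c1
F4 | step 4 | (4R,5S)-5-(3,4-dimethoxyphenyl)-4-{[(3,4-dimethoxyphenyl)(methoxy)methoxy]methyl}oxolan-2-one (both acetal epimers) | COC(OC[C@@H]1[C@@H](c2ccc(OC)c(OC)c2)OC(=O)C1)c3ccc(OC)c(OC)c3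
F5 | step 4 | (2S,3R)-2-(3,4-dimethoxyphenyl)-3-{[(3,4-dimethoxyphenyl)(methoxy)methoxy]methyl}-5-[(trimethylsilyl)oxy]-2,3-dihydrofuran | COC(OC[C@@H]1[C@@H](c2ccc(OC)c(OC)c2)OC(O[Si](C)(C)C)=C1)c3ccc(OC)c(OC)c3
F6 | step 3 | 4-{bis[(trimethylsilyl)methoxy]methyl}-1,2-dimethoxybenzene | COc1ccc(C(OC[Si](C)(C)C)OC[Si](C)(C)C)cc1OC
F7 | step 6 | (S)-(3,4-dimethoxyphenyl)[(3R,4S,5S)-5-(3,4-dimethoxyphenyl)-4-(1,3-dithiolan-2-yl)oxolan-3-yl]methanol | COc1ccc([C@H]2OC[C@H]([C@H](O)c3ccc(OC)c(OC)c3)[C@@H]2C4SCCS4)cc1OC
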